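**Plan**
- Retrosynthesis: first the five O-benzyl groups, then the ester bond O3–C(=O) (to tetra-O-benzyl-epicatechin and O-benzylvanillic acid), then the C2–C1' bond between ring C and ring B (key step), then the C3–O bond, then C3=C4 (Wittig) and C4–C4a (ortho-formylation of the ring A phenol).
- Forward: ring A is bought; C4 is added as a formyl group, C3 and C2 by a Wittig reaction, and ring C closes as a lactol (O1–C2) after conjugate reduction. The C3 oxygen is then installed, ring B is joined at C2, the ester is made and the benzyl groups are removed.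
- Enabling feature: C2 of ring C lies between the ring oxygen O1 and the oxygen-bearing C3, and its aryl group is cis to the C3 oxygen. C2 can therefore be an O1-stabilised oxocarbenium carbon that receives the aryl group from boron held on O3, through a five-membered C1'–B–O3–C3–C2 array (temporary dioxaborolane ring).
- Stereochemistry: C3 (R) comes from L-proline-catalysed α-aminoxylation; C2 (R) is set from C3 by the cis delivery; no later step touches either centre.

Key step: step 5

Assumption: lactols 7, 8 and 9 are mixtures of C2 epimers (ring–chain tautomers), so their SMILES carry no descriptor at C2; this is harmless because C2 is planarised in step 5.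

**Step 1**
Reactants: 1 3,5-bis(benzyloxy)phenol; 2 formaldehyde (used as paraformaldehyde)
Product: 3 2,4-bis(benzyloxy)-6-hydroxybenzaldehyde
Conditions: (CH2O)n (6 equiv), MgCl2 (1.5 equiv), Et3N (3.8 equiv), MeCN, reflux; 1 M HCl work-up
Reagents that add atoms: none
Why: Magnesium-mediated ortho-formylation (Casnati–Skattebøl reaction): the magnesium phenoxide delivers formaldehyde only ortho to the phenol oxygen (the two ortho positions of 1 are equivalent) and a second formaldehyde accepts hydride from the magnesium salicyl alkoxide, so the carbon that becomes C4 is placed without regioisomers and the benzyl ethers are untouched.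

**Step 2**
Reactants: 3 2,4-bis(benzyloxy)-6-hydroxybenzaldehyde; 4 (triphenylphosphoranylidene)acetaldehyde
Product: 5 (E)-3-[2,4-bis(benzyloxy)-6-hydroxyphenyl]prop-2-enal
Conditions: 4 (1.3 equiv), toluene, 80 °C
Reagents that add atoms: none
Why: Wittig reaction of the stabilised formylmethylene ylide should give the (E)-enal and adds the carbons that become C3 and C2, the latter already at the aldehyde oxidation level; the free phenol is tolerated by this weakly basic ylide.

**Step 3**
Reactants: 5 (E)-3-[2,4-bis(benzyloxy)-6-hydroxyphenyl]prop-2-enal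
Product: 7 5,7-bis(benzyloxy)chroman-2-ol (C2 epimer mixture), via open-chain hydroxy aldehyde 6 (not isolated)
Conditions: Hantzsch ester (1.2 equiv), Bn2NH2+ CF3CO2− (10 mol %), THF, rt → 40 °C
Reagents that add atoms: none
Why: Iminium-catalysed transfer hydrogenation with a Hantzsch ester reduces only the conjugated C=C bond (aldehyde and benzyl ethers remain), and the saturated hydroxy aldehyde 6 closes by hemiacetal formation (6-exo-trig attack of the phenol oxygen on the formyl group) to the lactol, which forms ring C with C2 at the acetal oxidation level.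

**Step 4**
Reactants: 7 5,7-bis(benzyloxy)chroman-2-ol
Product: 9 (3R)-5,7-bis(benzyloxy)chromane-2,3-diol (C2 epimer mixture), via aminooxy lactol 8 (not isolated)
Conditions: L-proline (20 mol %), PhNO (1.0 equiv), MeCN, −20 °C; then AcOH, Zn dust, 0 °C → rt
Reagents that add atoms: nitrosobenzene, O=Nc1ccccc1
Why: Proline enamine catalysis (α-aminoxylation, an O-selective nitroso aldol reaction) acts on the open-chain aldehyde in equilibrium with the lactol, the carboxylic acid of L-proline guiding the nitroso oxygen to the enamine face that gives the (R)-α-oxy aldehyde, and zinc in acetic acid then cleaves the weak N–O bond without touching the benzyl ethers or the hemiacetal, so C3 is set as (3R).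

**Step 5**
Reactants: 9 (3R)-5,7-bis(benzyloxy)chromane-2,3-diol; 10 [3,4-bis(benzyloxy)phenyl]boronic acid
Product: 12 (2R,3R)-5,7-bis(benzyloxy)-2-[3,4-bis(benzyloxy)phenyl]chroman-3-ol (tetra-O-benzyl-(−)-epicatechin), via cyclic aryl boronate 11 (not isolated)
Conditions: 10 (1.2 equiv), 4 Å MS, CH2Cl2, rt; then BF3·OEt2 (0.5 equiv), −78 → −20 °C; aq. NaHCO3
Reagents that add atoms: none
Why: Proposed new method: the lactol diol condenses with boronic acid 10 to the cis-fused dioxaborolane 11 (both C2 epimers funnel into it by mutarotation), which turns the anomeric hydroxyl into a boron-bound leaving group and fixes the aryl donor on O3; BF3 then triggers heterolysis of the C2–O(B) bond with help from the lone pair of ring oxygen O1, and the aryl group (ipso carbon para to a benzyloxy donor) shifts from the now oxide/fluoride-ligated, electron-rich boron to the oxocarbenium carbon through a five-membered C1'–B–O3–C3–C2 transition state. The closest known reaction types are the Petasis borono-Mannich reaction of α-hydroxy aldehydes, the cis-selective addition of aryl boronic esters to cyclic N-acyliminium ions with a neighbouring hydroxyl group, and the addition of boronates to 2H-chromene acetals; what is new is the transfer to a saturated chroman-2-yl oxocarbenium ion from a boronate that bridges the leaving group and the directing oxygen. No ring of the target is closed: the temporary five-membered dioxaborolane arises by twofold B–O condensation across the cis-2,3-diol and is opened again in the same operation, boron being removed on aqueous work-up. The new stereocentre C2 is controlled by C3, because boron held on O3 can reach only the face of the cation on which O3 stands, which should give the 2,3-cis (2R,3R) product that an untethered nucleophile (adding anti to O3) would not give. The step needs this face selectivity and must outrun Friedel–Crafts attack by the electron-rich ring A and loss of the C3 proton; the tether (transfer inside an ion pair), low temperature and dilution are meant to secure this.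

**Step 6**
Reactants: 12 (2R,3R)-5,7-bis(benzyloxy)-2-[3,4-bis(benzyloxy)phenyl]chroman-3-ol; 13 4-(benzyloxy)-3-methoxybenzoic acid
Product: 14 (2R,3R)-5,7-bis(benzyloxy)-2-[3,4-bis(benzyloxy)phenyl]chroman-3-yl 4-(benzyloxy)-3-methoxybenzoate
Conditions: 13 (1.5 equiv), DCC (1.5 equiv), DMAP (0.3 equiv), CH2Cl2, 0 °C → rt
Reagents that add atoms: none
Why: Steglich esterification (carbodiimide activation with DMAP acyl transfer) acylates the only free hydroxyl group, the secondary 3-OH, with retention at C3, as in the galloylation of benzylated flavan-3-ols.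

**Step 7**
Reactants: 14 (2R,3R)-5,7-bis(benzyloxy)-2-[3,4-bis(benzyloxy)phenyl]chroman-3-yl 4-(benzyloxy)-3-methoxybenzoate
Product: 15 (2R,3R)-2-(3,4-dihydroxyphenyl)-5,7-dihydroxychroman-3-yl 4-hydroxy-3-methoxybenzoate
Conditions: H2 (1 atm), 20% Pd(OH)2/C, THF–MeOH (1:1), rt
Reagents that add atoms: none
Why: Hydrogenolysis over Pearlman's catalyst should remove all five benzyl ethers in one operation while the aryl ester and the ring C ether bond stay intact under these mild neutral conditions, so neither stereocentre is touched and the target results.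

**Compound list**
1 | 3,5-bis(benzyloxy)phenol | Oc1cc(OCc2ccccc2)cc(OCc2ccccc2)c1 | starting material
2 | formaldehyde (as paraformaldehyde) | C=O | starting material
3 | 2,4-bis(benzyloxy)-6-hydroxybenzaldehyde | O=Cc1c(O)cc(OCc2ccccc2)cc1OCc1ccccc1 | intermediate
4 | (triphenylphosphoranylidene)acetaldehyde | O=CC=P(c1ccccc1)(c1ccccc1)c1ccccc1 | starting material
5 | (E)-3-[2,4-bis(benzyloxy)-6-hydroxyphenyl]prop-2-enal | O=C/C=C/c1c(O)cc(OCc2ccccc2)cc1OCc1ccccc1 | intermediate
6 | 3-[2,4-bis(benzyloxy)-6-hydroxyphenyl]propanal (not isolated) | O=CCCc1c(O)cc(OCc2ccccc2)cc1OCc1ccccc1 | intermediate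
7 | 5,7-bis(benzyloxy)chroman-2-ol | OC1CCc2c(OCc3ccccc3)cc(OCc3ccccc3)cc2O1 | intermediate
8 | (3R)-3-(anilinooxy)-5,7-bis(benzyloxy)chroman-2-ol (not isolated) | c1ccccc1NO[C@@H]1Cc2c(OCc3ccccc3)cc(OCc3ccccc3)cc2OC1O | intermediate
9 | (3R)-5,7-bis(benzyloxy)chromane-2,3-diol | O[C@@H]1Cc2c(OCc3ccccc3)cc(OCc3ccccc3)cc2OC1O | intermediate
10 | [3,4-bis(benzyloxy)phenyl]boronic acid | OB(O)c1ccc(OCc2ccccc2)c(OCc2ccccc2)c1 | starting material
11 | cis-fused cyclic O2,O3-[3,4-bis(benzyloxy)phenyl]boronate of 9 (not isolated) | O1[C@@H]2Cc3c(OCc4ccccc4)cc(OCc4ccccc4)cc3O[C@@H]2OB1c1ccc(OCc2ccccc2)c(OCc2ccccc2)c1 | intermediate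
12 | (2R,3R)-5,7-bis(benzyloxy)-2-[3,4-bis(benzyloxy)phenyl]chroman-3-ol | O[C@@H]1Cc2c(OCc3ccccc3)cc(OCc3ccccc3)cc2O[C@@H]1c1ccc(OCc2ccccc2)c(OCc2ccccc2)c1 | intermediate
13 | 4-(benzyloxy)-3-methoxybenzoic acid | COc1cc(C(=O)O)ccc1OCc1ccccc1 | starting material
14 | (2R,3R)-5,7-bis(benzyloxy)-2-[3,4-bis(benzyloxy)phenyl]chroman-3-yl 4-(benzyloxy)-3-methoxybenzoate | COc1cc(C(=O)O[C@@H]2Cc3c(OCc4ccccc4)cc(OCc4ccccc4)cc3O[C@@H]2c2ccc(OCc3ccccc3)c(OCc3ccccc3)c2)ccc1OCc1ccccc1 | intermediate
15 | (2R,3R)-2-(3,4-dihydroxyphenyl)-5,7-dihydroxychroman-3-yl 4-hydroxy-3-methoxybenzoate | COc1cc(C(=O)O[C@@H]2Cc3c(O)cc(O)cc3O[C@@H]2c2ccc(O)c(O)c2)ccc1O | target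

**Count**
Total steps: 7. Longest linear sequence: 7 steps (1 → 15).

**Steps most likely to fail**

Step 5 (Proposed new method). Ionisation at C2 may not be followed quickly enough by the aryl shift. The cation could then be captured by ring A of a second molecule, lose the C3 proton (erasing C3), or take the aryl group from an untethered boron species on the face anti to O3, and the boronic acid could protodeboronate.
The fallback uses known chemistry, sets out from 9 and returns at 12. Oxidation of the lactol with Fétizon's reagent (Ag2CO3 on Celite, toluene, reflux) should give (R)-5,7-bis(benzyloxy)-3-hydroxychroman-2-one F1. Addition of 3,4-bis(benzyloxy)phenyllithium (2.2 equiv, from purchased 4-bromo-1,2-bis(benzyloxy)benzene and n-BuLi, THF, −78 °C; the first equivalent deprotonates 3-OH) should give the hemiketal (3R)-5,7-bis(benzyloxy)-2-[3,4-bis(benzyloxy)phenyl]chromane-2,3-diol F2. Ionic reduction (Et3SiH, BF3·OEt2, CH2Cl2, −78 → −30 °C) then passes through the 2-aryl oxocarbenium ion, which takes hydride axially on the face anti to the pseudoaxial C3 oxygen, as in reductive etherifications to 2,3-cis flavans, and should give 12. In this variant the C2–aryl bond comes from a carbonyl addition and the C2 configuration from hydride delivery.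

Step 4. The lactol may release too little free aldehyde for enamine formation, nitrosobenzene may attack the electron-rich ring or react N-selectively, the α-oxy aldehyde may epimerise in its open form, and the aniline set free on N–O cleavage may condense with the hemiacetal.
The fallback sets out from 3 and returns at 9, replacing steps 2–4. Wittig reaction with ethyl (triphenylphosphoranylidene)acetate (toluene, 50 °C) should give ethyl (E)-3-[2,4-bis(benzyloxy)-6-hydroxyphenyl]prop-2-enoate F3. Sharpless asymmetric dihydroxylation with (DHQ)2PHAL, K2OsO2(OH)4 and NMO (acetone–water; NMO rather than ferricyanide to spare the phenol) should give ethyl (2R,3S)-3-[2,4-bis(benzyloxy)-6-hydroxyphenyl]-2,3-dihydroxypropanoate F4, with the face chosen by the ligand. Ionic hydrogenation (Et3SiH, TFA, CH2Cl2, 0 °C) removes only the benzylic hydroxyl, whose cation is stabilised by the ortho and para oxygens, and the acid closes the lactone to (R)-5,7-bis(benzyloxy)-3-hydroxychroman-2-one F1. DIBAL (2.2 equiv, CH2Cl2, −78 °C) then reduces the lactone to 9.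

Step 3. The Z-iminium ion may close onto the phenol to a 2-aminochromene or benzopyrylium ion that takes hydride at C2 instead of C4, and the electron-rich enal may accept hydride slowly.
The fallback sets out from 3 and returns at 7, replacing steps 2–3 by a cycloaddition. Reduction with NaBH4 (MeOH, 0 °C) should give 3,5-bis(benzyloxy)-2-(hydroxymethyl)phenol F5, used crude. Heating in neat ethyl vinyl ether (sealed tube, 120–150 °C) dehydrates it to the ortho-quinone methide, which is trapped by inverse-demand hetero-Diels–Alder reaction to 5,7-bis(benzyloxy)-2-ethoxychromane F6. Hydrolysis of the acetal (1 M HCl, THF, rt) then gives 7.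

**Further compounds**
F1 | step 5 | (R)-5,7-bis(benzyloxy)-3-hydroxychroman-2-one | O[C@@H]1Cc2c(OCc3ccccc3)cc(OCc3ccccc3)cc2OC1=O
F2 | step 5 | (3R)-5,7-bis(benzyloxy)-2-[3,4-bis(benzyloxy)phenyl]chromane-2,3-diol | O[C@@H]1Cc2c(OCc3ccccc3)cc(OCc3ccccc3)cc2OC1(O)c1ccc(OCc2ccccc2)c(OCc2ccccc2)c1
F3 | step 4 | ethyl (E)-3-[2,4-bis(benzyloxy)-6-hydroxyphenyl]prop-2-enoate | CCOC(=O)/C=C/c1c(O)cc(OCc2ccccc2)cc1OCc1ccccc1
F4 | step 4 | ethyl (2R,3S)-3-[2,4-bis(benzyloxy)-6-hydroxyphenyl]-2,3-dihydroxypropanoate | CCOC(=O)[C@H](O)[C@@H](O)c1c(O)cc(OCc2ccccc2)cc1OCc1ccccc1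
F5 | step 3 | 3,5-bis(benzyloxy)-2-(hydroxymethyl)phenol | OCc1c(O)cc(OCc2ccccc2)cc1OCc1ccccc1
F6 | step 3 | 5,7-bis(benzyloxy)-2-ethoxychromane | CCOC1CCc2c(OCc3ccccc3)cc(OCc3ccccc3)cc2O1
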